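Assumption: the β-dicarbonyl compounds 10–13 are written as keto tautomers although they will be largely enolised, and 13 may hold its ring double bond exocyclic (C8a=C8); all these forms give the same enolates. Compounds 7, 8 and 10–17 are racemic.

Abbreviations: prenyl = 3-methylbut-2-en-1-yl; MOM = methoxymethyl; Ar = 2,4-bis(methoxymethoxy)-3-prenylphenyl. Chroman numbering (O1, C2, C3, C4, C4a, C5–C8, C8a; ring B C1'–C6') is used for the target and for the open-chain atoms that end up at these positions.

## The problem

Licoricidin is a (3R)-isoflavan: a chroman (rings A and C) that carries a 2,4-dihydroxy-3-prenylphenyl ring B on C3. Ring A is a fully differentiated phloroglucinol: the oxygen on C8a is the ring ether O1, that on C5 is a methyl ether, that on C7 is a free phenol, and the prenyl group sits on C6, not on C8. Prenylation or ring closure of a preformed symmetric phloroglucinol gives 6/8 mixtures, so this regiochemistry is the main constitutional problem. C3 is the only stereocentre. It lies between two methylene groups and no other centre can control it, so it must be set by a catalyst. It is configurationally labile only while C4 is a carbonyl group, which invites a dynamic resolution at that stage. The two prenyl groups, each ortho to a phenol, rule out catalytic hydrogenation and hydrogenolysis and cyclise to chromans under strong acid. The electron-rich rings also make a C4 cation easy to form and easy to divert. What makes a ring-building approach possible is that the oxygens on C5, C7 and C8a alternate with the carbon substituents on C4a and C6, the pattern of a folded triketide in which C5 is an ester carbon and C4a a nucleophilic carbon. If O1 is tied to C8a before folding, the ring can close in only one sense.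

## Retrosynthesis

**Protecting groups (20 from 19).** The last step only removes three MOM ethers from 19. MOM is chosen because it directs the two lithiations that build ring B and survives every basic step. One mild acid treatment at the end is the price.

**C4 methylene and the stereocentre (19 from 18 from 17).** The C4–H bond is traced back to the C4–OH bond of the cis-alcohol 18, and 18 to the racemic ketone 17. Keeping a carbonyl on C4 until late has two advantages over setting C3 by alkylation or alkene hydrogenation. It is what the ring construction delivers, and it makes C3 epimerisable, so a transfer hydrogenation can funnel both enantiomers of 17 into one alcohol without touching the prenyl groups. The forward steps must reduce a hindered, electron-rich aryl ketone with catalyst control and then remove the benzylic oxygen without disturbing C3.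

**O5 versus O7 (17 from 16 from 15).** The methyl on O5 and the MOM on O7 are removed to reach the diol 15. In 15 the 5-hydroxyl is hydrogen-bonded to the C4 carbonyl and the 7-hydroxyl is not, so the two can be told apart in the forward direction without a blocking group strategy. Capping O5 before the reduction also closes the only path by which ring C could open and reclose through the other ortho oxygen.

**Ring A (15 from 13, the key cut).** The C4a–C5 bond is cut and C5 becomes a methyl ester, which unfolds ring A into the β-keto ester side chain of the dihydropyranone 13. This is preferred to cutting ring C of a prenylated phloroglucinol because 13 already has O1 bound to C8a and the prenyl group on the carbon that becomes C6, so the 6-prenyl pattern is fixed by connectivity. The precursor has no aromatic ring A and is made from commodity chemicals. The forward reaction must be a Claisen closure from C4a onto C5 that outruns any aldol closure.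

**Ring C of 13 (13 from 12 from 11 + 8).** The O1–C8a bond (cyclodehydration) and the C4–C4a bond (acylation) are cut, giving the diketo ester 11 as a terminal nucleophile and the hydroxy Weinreb amide 8 as acyl donor. Cutting C4–C4a joins the two halves of the molecule at the only carbonyl that has no enolisable partner on the ring B side. Carrying the C2 hydroxyl of 8 as an alkoxide removes the risk of β-elimination without a protecting group. The open-chain 12 must be cyclised at once so that it does not fold by itself.

**Triketide chain (11 from 10 from 9 + 3).** The C8–C8a bond is cut (acetylation of a β-keto ester dianion) and then the C6–prenyl bond (alkylation of methyl acetoacetate 9 with prenyl bromide 3). Placing the prenyl group first, at the most acidic carbon of the simplest precursor, avoids any later choice between C6 and C8.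

**Ring B acyl donor (8 from 7 from 6 from 5 from 4 from 2 from 1).** The amide 8 comes from ester 7, whose CH2OH carbon (C2) is cut off as formaldehyde to give the arylacetate 6. The aryl–CH2 bond of 6 is cut to the bromide 5 and a zinc ester enolate. Bromine and prenyl are traced to two successive ortho-lithiations of resorcinol bis-MOM ether 2, made from resorcinol 1. Lithiation between the two oxygens places the ring B prenyl group without ambiguity, which electrophilic prenylation cannot do.

## Roads not taken

Alternative 1: The C3–C1' and C4–C4a bonds are cut together. In the forward step the ring B aryl pinacol boronate A2 is converted into a vinyl boron ate complex with a vinyl-metal linchpin. A palladium catalyst with a chiral bisphosphine inserts into the ring A aryl triflate A3, and the aryl–palladium species triggers migration of the ring B aryl group from boron to carbon. The product is the secondary boronate A1 with C3 set by the catalyst; C2 would follow by one-carbon homologation of the C–B bond, oxidation and etherification onto O1. This road is more convergent than the chosen one, sets the stereocentre in the bond-forming step and never has an oxygen on C4 to remove; in stereocontrol and in the length of the endgame it is better. Its weak points are structural. A3 is a fully substituted benzene whose 6-prenyl pattern must still be solved by classical phenol chemistry, so the hardest problem of the target is only moved into a starting material. Its triflate is flanked by two ortho oxygen substituents, and A2 is an ortho-alkoxy, electron-rich boronate, a combination that works against both oxidative addition and the migration. Against the better stereochemical step, the chosen plan sets regiochemistry that is fixed by construction and starting materials that need no aromatic substitution on ring A at all.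

Alternative 2: C3 is inserted as a single carbon between C2 and C4. The ring B aryl chlorodiazirine A6 is heated with the ring A benzofuran A5; the aryl chlorocarbene adds to the furan double bond and the cyclopropane opens with loss of chloride, enlarging the furan to the benzopyrylium salt A4. Reduction, two bromine-to-prenyl exchanges and fluoride deprotection would follow. The skeleton arises in one step from two flat aromatics. The prenyl groups come last, so the reduction that sets C3 could even be an alkene hydrogenation, and the final deprotection needs no acid; in these respects it is better than the chosen plan. Against it stand several points. The diazirine would have to be made from a doubly ortho-oxygenated, electron-rich arene, whose carbene is a poor electrophile. The substitution pattern of ring A is again pushed into the preparation of A5. Enantioselective reduction of a 3-aryl benzopyrylium is not an established operation. Two late prenylations through aryl-metal species must each give the linear isomer. The chosen plan has one unproven step instead of three and carries both prenyl groups from the first steps.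

Alternative 3: Ring B is cut at C1'–C6' and C2'–C3'. The enolate of the chroman-3-ylacetate A8 adds to the enone A9 and a base-mediated Claisen condensation closes the 2-prenylcyclohexane-1,3-dione A7, to be dehydrogenated to the resorcinol later. Like the chosen plan it builds an aromatic ring from carbonyl precursors, and the prenyl group falls between the two oxygens without any directed metalation. It has three drawbacks. It spends the ring-construction logic on ring B, whose pattern one lithiation solves, and leaves ring A of A8, with the difficult pattern, to be made conventionally and in enantiopure form. Aromatisation of A7 is an oxidation, and the usual oxidants or dehydrogenation catalysts endanger two trisubstituted alkenes and an electron-rich chroman. The enone A9 is prone to polymerise and to quench the ester enolate. In the chosen plan aromatisation is a redox-neutral tautomerisation, and the ring that is built is the one whose regiochemistry is hard.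

Key step: step 10

## Route

Step 1
Reactants: 1 resorcinol
Product: 2 1,3-bis(methoxymethoxy)benzene
Conditions: NaH, MOMCl, DMF, 0 °C → rt
Reagents that add atoms: chloromethyl methyl ether, COCCl
Why: Williamson-type O-alkylation of the bis-phenoxide; the acetal ethers direct the two ortho-lithiations that follow and withstand every basic step of the route.

Step 2
Reactants: 2 1,3-bis(methoxymethoxy)benzene; 3 prenyl bromide (1-bromo-3-methylbut-2-ene)
Product: 4 1,3-bis(methoxymethoxy)-2-prenylbenzene
Conditions: n-BuLi, THF, 0 °C; CuI (10 mol %), prenyl bromide, −78 °C → rt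
Reagents that add atoms: none
Why: Directed ortho-metalation at the position flanked by both acetal oxygens, then copper-catalysed allylic substitution; copper keeps the attack at the primary carbon of the bromide, so the linear prenyl group results.

Step 3
Reactants: 4 1,3-bis(methoxymethoxy)-2-prenylbenzene
Product: 5 1-bromo-2,4-bis(methoxymethoxy)-3-prenylbenzene
Conditions: n-BuLi, TMEDA, THF, −20 → 0 °C; BrCCl2CCl2Br, −78 °C
Reagents that add atoms: 1,2-dibromo-1,1,2,2-tetrachloroethane, ClC(Cl)(Br)C(Cl)(Cl)Br
Why: Second directed ortho-metalation, now next to one MOM ether (the two open ortho positions are equivalent), and bromine transfer from the polyhaloethane; no electrophilic brominating agent that could attack the prenyl double bond is used.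

Step 4
Reactants: 5 1-bromo-2,4-bis(methoxymethoxy)-3-prenylbenzene
Product: 6 ethyl 2-Ar-acetate
Conditions: BrZnCH2CO2Et (from ethyl bromoacetate, Zn, THF), Pd2(dba)3 (2 mol %), P(t-Bu)3 (8 mol %), THF, rt → 50 °C
Reagents that add atoms: ethyl bromoacetate, CCOC(=O)CBr (used as its zinc enolate)
Why: Palladium-catalysed α-arylation of a zinc ester enolate (Reformatsky–Negishi-type coupling); the neutral zinc enolate tolerates acetals and alkene, and the bulky trialkylphosphine handles the ortho-substituted bromide.

Step 5
Reactants: 6 ethyl 2-Ar-acetate
Product: 7 ethyl 2-Ar-3-hydroxypropanoate (racemic)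
Conditions: (CH2O)n, K2CO3 (20 mol %), DMSO, rt
Reagents that add atoms: paraformaldehyde (formaldehyde), C=O
Why: Base-catalysed aldol addition of an arylacetate to formaldehyde (hydroxymethylation, as in tropic ester synthesis); catalytic carbonate at room temperature should stop at the mono-adduct without dehydration. The new centre (later C3) is racemic on purpose.

Step 6
Reactants: 7 ethyl 2-Ar-3-hydroxypropanoate
Product: 8 2-Ar-3-hydroxy-N-methoxy-N-methylpropanamide (racemic)
Conditions: MeNH(OMe)·HCl, i-PrMgCl, THF, −20 → 0 °C
Reagents that add atoms: N,O-dimethylhydroxylamine hydrochloride, CNOC.Cl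
Why: Weinreb amide formation by aminolysis of the ester with the chloromagnesium amide; the hydroxyl travels as its magnesium alkoxide, which cannot be eliminated.

Step 7
Reactants: 9 methyl acetoacetate; 3 prenyl bromide
Product: 10 methyl 2-acetyl-5-methylhex-4-enoate (racemic)
Conditions: NaH, THF, 0 °C; prenyl bromide, 0 °C → rt
Reagents that add atoms: none
Why: C-alkylation of the sodium enolate of a β-keto ester with an allylic bromide; a slight excess of 9 limits dialkylation.

Step 8
Reactants: 10 methyl 2-acetyl-5-methylhex-4-enoate
Product: 11 methyl 2-prenyl-3,5-dioxohexanoate (racemic)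
Conditions: NaH, THF, 0 °C; n-BuLi, 0 °C; MeC(O)N(OMe)Me, −78 → 0 °C; aq. HCl
Reagents that add atoms: N-methoxy-N-methylacetamide, CON(C)C(C)=O
Why: Weiler dianion of a β-keto ester acylated at its terminal carbon by a Weinreb amide; the chelated tetrahedral adduct prevents over-reaction and gives the 3,5-diketo ester.

Step 9
Reactants: 11 methyl 2-prenyl-3,5-dioxohexanoate; 8 2-Ar-3-hydroxy-N-methoxy-N-methylpropanamide
Product: 13 methyl 4-(3-Ar-4-oxo-3,4-dihydro-2H-pyran-6-yl)-3-oxo-2-prenylbutanoate, via hydroxy triketo ester 12 (not isolated)
Conditions: 11 (1.5 equiv), LDA (4.6 equiv), THF, −78 → 0 °C; lithium alkoxide of 8 (LDA 1.0 equiv, THF, −78 °C), −78 → −20 °C; AcOH; crude, TsOH·H2O (10 mol %), CH2Cl2, 4 Å MS, 0 °C → rt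
Reagents that add atoms: none
Why: Polyanion acylation: the trianion of 11 reacts at its last-formed terminal carbanion (later C4a) with the Weinreb amide, whose hydroxyl is masked as the lithium alkoxide so that α-deprotonation cannot end in β-elimination. On acid treatment the C2 hydroxyl of 12 adds to the C8a ketone, the only six-membered option, and loss of water gives the vinylogous ester 13; the aryl-bearing centre stays racemic.

Step 10
Reactants: 13 methyl 4-(3-Ar-4-oxo-3,4-dihydro-2H-pyran-6-yl)-3-oxo-2-prenylbutanoate
Product: 15 3-Ar-5,7-dihydroxy-6-prenylchroman-4-one (racemic), via non-aromatised Claisen adduct 14 (not isolated)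
Conditions: NaOMe (3 equiv), MeOH–THF, 0 °C → rt; aq. HCl to pH 4
Reagents that add atoms: none
Why: Proposed new method: methoxide equilibrates the C6 and C8 enolates of 13; the C8 enolate is a dienolate running through C8a and C4a to the C4 carbonyl, its C4a terminus adds to the ester carbon C5, methoxide leaves (14) and two enolisations give the aromatic ring. The closest known reaction type is the base-mediated Claisen cyclisation of 3,5,7-triketo esters to acylphloroglucinols and of pyranone-tethered β-keto esters to 5,7-dihydroxychromones; a 2,3-dihydropyran-4-one has not served as the masked diketone. Ring A closes in a 6-(enolexo)-exo-trig mode. No stereocentre is formed and C3 stays racemic, which is wanted because step 13 sets it. The step needs Claisen closure from C4a onto C5 to beat aldol closure from C6 onto C4; the prenyl group on C6 makes that aldol adduct quaternary and unable to aromatise, so it can only revert, and the C4 carbonyl is a deactivated vinylogous ester. Because O1 already bridges C2 and C8a, the new ring can fuse only in the sense that puts the prenyl group on C6. Aromatisation and phenoxide formation make the closure irreversible.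

Step 11
Reactants: 15 3-Ar-5,7-dihydroxy-6-prenylchroman-4-one
Product: 16 3-Ar-5-hydroxy-7-(methoxymethoxy)-6-prenylchroman-4-one (racemic)
Conditions: MOMCl (1.1 equiv), i-Pr2NEt, CH2Cl2, 0 °C
Reagents that add atoms: chloromethyl methyl ether, COCCl
Why: Selective O-alkylation of the free, more acidic 7-hydroxyl; the 5-hydroxyl is hydrogen-bonded to the C4 carbonyl and does not react under amine-base conditions.

Step 12
Reactants: 16 3-Ar-5-hydroxy-7-(methoxymethoxy)-6-prenylchroman-4-one
Product: 17 3-Ar-5-methoxy-7-(methoxymethoxy)-6-prenylchroman-4-one (racemic)
Conditions: MeI, K2CO3, acetone, 45 °C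
Reagents that add atoms: iodomethane, CI
Why: Williamson methylation of the chelated phenol; C3–H is far less acidic than the phenol under carbonate conditions. Once O5 is capped, ring C can no longer open and reclose through O5, so the prenyl group cannot end up on C8.

Step 13
Reactants: 17 3-Ar-5-methoxy-7-(methoxymethoxy)-6-prenylchroman-4-one
Product: 18 (3R,4R)-3-Ar-5-methoxy-7-(methoxymethoxy)-6-prenylchroman-4-ol (3-aryl and 4-hydroxyl cis)
Conditions: RuCl(p-cymene)[(R,R)-TsDPEN] (3 mol %), HCO2H–Et3N (5:2), EtOAc, 40 °C
Reagents that add atoms: none
Why: Noyori asymmetric transfer hydrogenation with dynamic kinetic resolution: the amine racemises C3 through the enol, the (R,R)-catalyst should reduce the (3R)-ketone faster and deliver hydride to C4 anti to the 3-aryl group, so the catalyst sets both centres as cis-(3R,4R). Isolated alkenes are not reduced by this catalyst.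

Step 14
Reactants: 18 (3R,4R)-3-Ar-5-methoxy-7-(methoxymethoxy)-6-prenylchroman-4-ol
Product: 19 (3R)-3-Ar-5-methoxy-7-(methoxymethoxy)-6-prenylchromane
Conditions: Et3SiH (10 equiv), CF3CO2H (3 equiv), CH2Cl2, −40 → −20 °C
Reagents that add atoms: none
Why: Ionic deoxygenation: the benzylic alcohol, stabilised by two ortho and one para oxygen, ionises with little acid at low temperature and the silane delivers hydride to C4. C3 is not part of the cation and keeps its configuration; limited acid and low temperature are chosen to spare the acetals and the prenyl groups.

Step 15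
Reactants: 19 (3R)-3-Ar-5-methoxy-7-(methoxymethoxy)-6-prenylchromane
Product: 20 licoricidin, 4-[(3R)-7-hydroxy-5-methoxy-6-prenylchroman-3-yl]-2-prenylbenzene-1,3-diol
Conditions: HCl (aq., 3 M), MeOH, 40 °C
Reagents that add atoms: none
Why: Acid-catalysed acetal exchange with methanol removes the three MOM groups; dilute acid at mild temperature is the usual way to unmask prenylated phenols and should not cyclise them to chromans.

## Compound list

1 | resorcinol | Oc1cccc(O)c1 | starting material
2 | 1,3-bis(methoxymethoxy)benzene | COCOc1cccc(OCOC)c1 | intermediate
3 | prenyl bromide (1-bromo-3-methylbut-2-ene) | CC(C)=CCBr | starting material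
4 | 1,3-bis(methoxymethoxy)-2-(3-methylbut-2-en-1-yl)benzene | COCOc1cccc(OCOC)c1CC=C(C)C | intermediate
5 | 1-bromo-2,4-bis(methoxymethoxy)-3-(3-methylbut-2-en-1-yl)benzene | COCOc1ccc(Br)c(OCOC)c1CC=C(C)C | intermediate
6 | ethyl 2-[2,4-bis(methoxymethoxy)-3-(3-methylbut-2-en-1-yl)phenyl]acetate | CCOC(=O)Cc1ccc(OCOC)c(CC=C(C)C)c1OCOC | intermediate
7 | ethyl 2-[2,4-bis(methoxymethoxy)-3-(3-methylbut-2-en-1-yl)phenyl]-3-hydroxypropanoate, racemic | CCOC(=O)C(CO)c1ccc(OCOC)c(CC=C(C)C)c1OCOC | intermediate
8 | 2-[2,4-bis(methoxymethoxy)-3-(3-methylbut-2-en-1-yl)phenyl]-3-hydroxy-N-methoxy-N-methylpropanamide, racemic | CON(C)C(=O)C(CO)c1ccc(OCOC)c(CC=C(C)C)c1OCOC | intermediate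
9 | methyl acetoacetate | COC(=O)CC(C)=O | starting material
10 | methyl 2-acetyl-5-methylhex-4-enoate, racemic | COC(=O)C(CC=C(C)C)C(C)=O | intermediate
11 | methyl 2-(3-methylbut-2-en-1-yl)-3,5-dioxohexanoate, racemic | COC(=O)C(CC=C(C)C)C(=O)CC(C)=O | intermediate
12 | methyl 8-[2,4-bis(methoxymethoxy)-3-prenylphenyl]-9-hydroxy-2-prenyl-3,5,7-trioxononanoate, mixture of diastereomers | COC(=O)C(CC=C(C)C)C(=O)CC(=O)CC(=O)C(CO)c1ccc(OCOC)c(CC=C(C)C)c1OCOC | intermediate (not isolated)
13 | methyl 4-{3-[2,4-bis(methoxymethoxy)-3-prenylphenyl]-4-oxo-3,4-dihydro-2H-pyran-6-yl}-3-oxo-2-prenylbutanoate, mixture of diastereomers | COC(=O)C(CC=C(C)C)C(=O)CC1=CC(=O)C(c2ccc(OCOC)c(CC=C(C)C)c2OCOC)CO1 | intermediate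
14 | 3-[2,4-bis(methoxymethoxy)-3-prenylphenyl]-6-prenyl-2,3-dihydro-4aH-chromene-4,5,7(6H)-trione, mixture of stereoisomers | O=C1C(CC=C(C)C)C(=O)C=C2OCC(c3ccc(OCOC)c(CC=C(C)C)c3OCOC)C(=O)C12 | intermediate (not isolated)
15 | 3-[2,4-bis(methoxymethoxy)-3-prenylphenyl]-5,7-dihydroxy-6-prenylchroman-4-one, racemic | O=C1c2c(O)c(CC=C(C)C)c(O)cc2OCC1c1ccc(OCOC)c(CC=C(C)C)c1OCOC | intermediate
16 | 3-[2,4-bis(methoxymethoxy)-3-prenylphenyl]-5-hydroxy-7-(methoxymethoxy)-6-prenylchroman-4-one, racemic | O=C1c2c(O)c(CC=C(C)C)c(OCOC)cc2OCC1c1ccc(OCOC)c(CC=C(C)C)c1OCOC | intermediate
17 | 3-[2,4-bis(methoxymethoxy)-3-prenylphenyl]-5-methoxy-7-(methoxymethoxy)-6-prenylchroman-4-one, racemic | COc1c(CC=C(C)C)c(OCOC)cc2OCC(c3ccc(OCOC)c(CC=C(C)C)c3OCOC)C(=O)c12 | intermediate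
18 | (3R,4R)-3-[2,4-bis(methoxymethoxy)-3-prenylphenyl]-5-methoxy-7-(methoxymethoxy)-6-prenylchroman-4-ol | COc1c(CC=C(C)C)c(OCOC)cc2OC[C@@H](c3ccc(OCOC)c(CC=C(C)C)c3OCOC)[C@@H](O)c12 | intermediate
19 | (3R)-3-[2,4-bis(methoxymethoxy)-3-prenylphenyl]-5-methoxy-7-(methoxymethoxy)-6-prenylchromane | COc1c(CC=C(C)C)c(OCOC)cc2OC[C@@H](c3ccc(OCOC)c(CC=C(C)C)c3OCOC)Cc12 | intermediate
20 | licoricidin, 4-[(3R)-7-hydroxy-5-methoxy-6-(3-methylbut-2-en-1-yl)chroman-3-yl]-2-(3-methylbut-2-en-1-yl)benzene-1,3-diol | COc1c(CC=C(C)C)c(O)cc2c1C[C@H](c1ccc(O)c(CC=C(C)C)c1O)CO2 | target

## Step count and least certain steps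

Total: 15 steps. Longest linear sequence: 13 steps (steps 1–6 and 9–15, from resorcinol); steps 7 and 8 form the short second branch.

**Step 10 (key step, proposed new method).** Three processes could divert it.
- Preferential enolisation at C6 would turn the ester into an unreactive enolate and stall the closure.
- Deprotonation at C3 followed by β-elimination of O1 would open ring C, after which ring A could form without the regiochemical lock.
- Methoxide could add to C8a.

Fallback with known chemistry: it sets out from 12, formed as in step 9 with the acid treatment left out. Methanolic KOH should effect the established Claisen cyclisation of a 3,5,7-triketo ester to the acylphloroglucinol 2-Ar-3-hydroxy-1-(2,4,6-trihydroxy-3-prenylphenyl)propan-1-one F1. A Mitsunobu etherification (PPh3, DIAD, THF) then closes O1–C2 and returns to the route at 15. The price is that the choice between the two ortho hydroxyls then rests only on the smaller steric demand next to C8–H.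

**Step 9.** Proton transfer from the amide to the strongly basic trianion could compete with acylation, and open-chain 12 could fold by aldol or Claisen reaction or close to a pyranone before the hydroxyl has cyclised. Fallback: it sets out from 8 and forms the C4–C4a bond by aldol addition instead of acylation.
- Silylation (Et3SiCl, imidazole) gives the triethylsilyl ether of 8, F2.
- DIBAL-H at −78 °C gives 2-Ar-3-(triethylsilyloxy)propanal F3.
- Addition of the trianion of 11 at −78 °C, where carbonyl addition outruns proton transfer, gives the 7-hydroxy-3,5-diketo ester F4.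
- Dess–Martin oxidation gives the silyl-protected triketo ester F5.
- TsOH·H2O in CH2Cl2–MeOH removes the silyl group and cyclises through 12, returning to the route at 13.

**Step 14.** The C4 cation could be intercepted by the 2'-oxygen with loss of its MOM group, could lose the proton on C3 and be re-protonated with erosion of the configuration, or the acid could start to hydrate or reduce a prenyl double bond. Fallback: it sets out from 18 and replaces hydride capture by sulfur capture and a radical reduction. Thiophenol in large excess with catalytic PPTS at −20 °C should trap the cation much faster than a silane and give (3R)-3-Ar-5-methoxy-7-(methoxymethoxy)-4-(phenylsulfanyl)-6-prenylchromane F6 as a mixture of C4 epimers. Bu3SnH and AIBN in toluene at 80 °C then cleave the benzylic C–S bond under neutral conditions and return to the route at 19.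

**Step 15.** Once a phenol is free, protonation of the neighbouring prenyl double bond and ring closure to a 2,2-dimethylchroman can compete with removal of the remaining acetals. Fallback: it sets out from 19 and avoids protic acid. Me3SiOTf with 2,2'-bipyridyl in MeCN at 0 °C converts aryl MOM ethers into aryl silyl ethers through pyridinium intermediates and should give the tris(trimethylsilyl) ether of licoricidin F7. Water or K2CO3 in MeOH then cleaves the silyl ethers and returns to the route at 20.

**Step 3.** Butyllithium could remove a proton from the doubly activated benzylic–allylic methylene of the prenyl group instead of the ring position. Fallback: the bromine is brought in with the starting material. Commercial 4-bromoresorcinol F8 is converted into 1-bromo-2,4-bis(methoxymethoxy)benzene F9 (NaH, MOMCl). LDA at −78 °C, which does not exchange the bromine, deprotonates the position between the two acetal oxygens, and CuI-catalysed reaction with 3 gives the prenyl group there. This replaces compounds 2 and 4 and returns to the route at 5.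

## Further compounds

F1 | step 10 | 2-[2,4-bis(methoxymethoxy)-3-prenylphenyl]-3-hydroxy-1-(2,4,6-trihydroxy-3-prenylphenyl)propan-1-one, racemic | OCC(c1ccc(OCOC)c(CC=C(C)C)c1OCOC)C(=O)c1c(O)cc(O)c(CC=C(C)C)c1O
F2 | step 9 | 2-[2,4-bis(methoxymethoxy)-3-prenylphenyl]-N-methoxy-N-methyl-3-(triethylsilyloxy)propanamide, racemic | CC[Si](CC)(CC)OCC(C(=O)N(C)OC)c1ccc(OCOC)c(CC=C(C)C)c1OCOC
F3 | step 9 | 2-[2,4-bis(methoxymethoxy)-3-prenylphenyl]-3-(triethylsilyloxy)propanal, racemic | CC[Si](CC)(CC)OCC(C=O)c1ccc(OCOC)c(CC=C(C)C)c1OCOC
F4 | step 9 | methyl 8-[2,4-bis(methoxymethoxy)-3-prenylphenyl]-7-hydroxy-3,5-dioxo-2-prenyl-9-(triethylsilyloxy)nonanoate, mixture of diastereomers | COC(=O)C(CC=C(C)C)C(=O)CC(=O)CC(O)C(CO[Si](CC)(CC)CC)c1ccc(OCOC)c(CC=C(C)C)c1OCOC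
F5 | step 9 | methyl 8-[2,4-bis(methoxymethoxy)-3-prenylphenyl]-3,5,7-trioxo-2-prenyl-9-(triethylsilyloxy)nonanoate, mixture of diastereomers | COC(=O)C(CC=C(C)C)C(=O)CC(=O)CC(=O)C(CO[Si](CC)(CC)CC)c1ccc(OCOC)c(CC=C(C)C)c1OCOC
F6 | step 14 | (3R)-3-[2,4-bis(methoxymethoxy)-3-prenylphenyl]-5-methoxy-7-(methoxymethoxy)-4-(phenylsulfanyl)-6-prenylchromane, mixture of C4 epimers | COc1c(CC=C(C)C)c(OCOC)cc2OC[C@@H](c3ccc(OCOC)c(CC=C(C)C)c3OCOC)C(Sc3ccccc3)c12
F7 | step 15 | (3R)-3-[2,4-bis(trimethylsilyloxy)-3-prenylphenyl]-5-methoxy-6-prenyl-7-(trimethylsilyloxy)chromane | COc1c(CC=C(C)C)c(O[Si](C)(C)C)cc2OC[C@@H](c3ccc(O[Si](C)(C)C)c(CC=C(C)C)c3O[Si](C)(C)C)Cc12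
F8 | step 3 | 4-bromoresorcinol (purchased) | Oc1ccc(Br)c(O)c1
F9 | step 3 | 1-bromo-2,4-bis(methoxymethoxy)benzene | COCOc1ccc(Br)c(OCOC)c1
A1 | alternative 1 | 2-{(1R)-1-[2,4-bis(methoxymethoxy)-3-prenylphenyl]-2-[6-(tert-butyldimethylsilyloxy)-2-methoxy-4-(methoxymethoxy)-3-prenylphenyl]ethyl}-4,4,5,5-tetramethyl-1,3,2-dioxaborolane | COc1c(CC=C(C)C)c(OCOC)cc(O[Si](C)(C)C(C)(C)C)c1C[C@H](c1ccc(OCOC)c(CC=C(C)C)c1OCOC)B1OC(C)(C)C(C)(C)O1
A2 | alternative 1 | 2-[2,4-bis(methoxymethoxy)-3-prenylphenyl]-4,4,5,5-tetramethyl-1,3,2-dioxaborolane | COCOc1ccc(B2OC(C)(C)C(C)(C)O2)c(OCOC)c1CC=C(C)C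
A3 | alternative 1 | 6-(tert-butyldimethylsilyloxy)-2-methoxy-4-(methoxymethoxy)-3-prenylphenyl trifluoromethanesulfonate | COc1c(CC=C(C)C)c(OCOC)cc(O[Si](C)(C)C(C)(C)C)c1OS(=O)(=O)C(F)(F)F
A4 | alternative 2 | 6,3'-dibromo-5-methoxy-7,2',4'-tris(triisopropylsilyloxy)isoflavylium chloride | COc1c(Br)c(O[Si](C(C)C)(C(C)C)C(C)C)cc2[o+]cc(cc12)-c1ccc(O[Si](C(C)C)(C(C)C)C(C)C)c(Br)c1O[Si](C(C)C)(C(C)C)C(C)C.[Cl-]
A5 | alternative 2 | 5-bromo-4-methoxy-6-(triisopropylsilyloxy)benzofuran | COc1c(Br)c(O[Si](C(C)C)(C(C)C)C(C)C)cc2occc12
A6 | alternative 2 | 3-[3-bromo-2,4-bis(triisopropylsilyloxy)phenyl]-3-chloro-3H-diazirine | ClC1(N=N1)c1ccc(O[Si](C(C)C)(C(C)C)C(C)C)c(Br)c1O[Si](C(C)C)(C(C)C)C(C)C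
A7 | alternative 3 | 4-[(3R)-5-methoxy-6-prenyl-7-(triisopropylsilyloxy)chroman-3-yl]-2-prenylcyclohexane-1,3-dione, mixture of epimers at the two ring centres | COc1c(CC=C(C)C)c(O[Si](C(C)C)(C(C)C)C(C)C)cc2c1C[C@H](C1CCC(=O)C(CC=C(C)C)C1=O)CO2
A8 | alternative 3 | methyl 2-[(3R)-5-methoxy-6-prenyl-7-(triisopropylsilyloxy)chroman-3-yl]acetate | COc1c(CC=C(C)C)c(O[Si](C(C)C)(C(C)C)C(C)C)cc2c1C[C@H](CC(=O)OC)CO2
A9 | alternative 3 | 7-methylocta-1,6-dien-3-one | C=CC(=O)CCC=C(C)C
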